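**Retrosynthetic overview**
1. Target ← BBr3 O-demethylation of its octamethyl ether; the second dihydrofuran ring (last ring formed) ← acid epimerisation of the cis ring made by rhodium-carbene C–H insertion into a 4-methoxybenzyl ether.
2. That carbene precursor ← tetracyclic aryl bromide + 3,5-dimethoxybenzoyl Weinreb amide; the seven-membered ring ← Friedel–Crafts closure of a 2,4-dimethoxybenzylic cation (from a stilbene) onto the 3,5-dimethoxyphenyl ring of the first dihydrofuran.
3. Key disconnection: the CH2–CH(aryl) bond of the seven-membered ring, formed by an intermolecular aldol (Ivanov) addition of the enediolate of (2,4-dimethoxyphenyl)acetic acid to a dihydrobenzofuran-4-carbaldehyde, then decarboxylative dehydration to the stilbene.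
4. The aldehyde ← the first dihydrofuran ring by a first enantioselective C–H insertion on a ketone built from 2,6-dibromo-3,5-dimethoxybenzyl silyl ether (from 3,5-dimethoxybenzyl alcohol).
5. Ring order: central benzene ring bought in; first dihydrofuran ring, then the seven-membered ring, then the second dihydrofuran ring.

Which enantiomer of Rh2(PTAD)4 delivers the 3S dihydrofuran and which the 3R one is fixed from the measured sense of the insertions.

Labels: Ca = O–CH(aryl) carbon of the first dihydrofuran ring; Cb = its CH(aryl) neighbour (also in the seven-membered ring); Cc = CH bearing the 2,4-dioxygenated phenyl ring; Cd = CH(aryl) carbon of the second dihydrofuran ring; Ce = its O–CH(aryl) carbon. Target: Ca S, Cb S, Cc S, Cd R, Ce R (both dihydrofurans 2,3-trans).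

**Route**

Step 1
Reactants: 1 (3,5-dimethoxyphenyl)methanol
Product: 2 [(3,5-dimethoxyphenyl)methoxy]tri(propan-2-yl)silane
Conditions: i-Pr3SiCl, imidazole, DMF, rt
Reagents that add atoms: chlorotri(propan-2-yl)silane, CC(C)[Si](Cl)(C(C)C)C(C)C
Why: Silylation of the primary alcohol; the bulky triisopropylsilyl ether is chosen because it resists migration to the neighbouring aryllithium in step 4 and survives BCl3 at low temperature in step 5.

Step 2
Reactants: 2 [(3,5-dimethoxyphenyl)methoxy]tri(propan-2-yl)silane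
Product: 3 [(2,6-dibromo-3,5-dimethoxyphenyl)methoxy]tri(propan-2-yl)silane
Conditions: NBS (2.1 equiv), MeCN, 0 °C to rt
Reagents that add atoms: N-bromosuccinimide, BrN1C(=O)CCC1=O
Why: Electrophilic aromatic bromination in which each bromine enters para to one methoxy group and ortho to the other (the two equivalent positions flanking the CH2O arm), the carbon between the two methoxy groups being the least reactive.

Step 3
Reactants: 4 3,5-dimethoxybenzoyl chloride
Product: 5 N,3,5-trimethoxy-N-methylbenzamide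
Conditions: MeNHOMe·HCl, Et3N (2.2 equiv), CH2Cl2, 0 °C to rt
Reagents that add atoms: N,O-dimethylhydroxylamine hydrochloride, CNOC.Cl
Why: Acylation of the hydroxylamine by the acid chloride (Weinreb amide formation) gives an acyl donor that stops cleanly at the ketone stage.

Step 4
Reactants: 3 [(2,6-dibromo-3,5-dimethoxyphenyl)methoxy]tri(propan-2-yl)silane; 5 N,3,5-trimethoxy-N-methylbenzamide
Product: 8 [3-bromo-4,6-dimethoxy-2-({[tri(propan-2-yl)silyl]oxy}methyl)phenyl](3,5-dimethoxyphenyl)methanone, via aryllithium 6 (not isolated), via lithium hemiaminal adduct 7 (not isolated)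
Conditions: n-BuLi (1.05 equiv), THF, −78 °C; then 5, −78 to 0 °C; cold 1 M HCl
Reagents that add atoms: none
Why: Lithium–bromine exchange at one of two equivalent bromides followed by Weinreb ketone synthesis, the chelated adduct preventing over-addition and the second bromide being kept for step 14.

Step 5
Reactants: 8 [3-bromo-4,6-dimethoxy-2-({[tri(propan-2-yl)silyl]oxy}methyl)phenyl](3,5-dimethoxyphenyl)methanone
Product: 9 [3-bromo-6-hydroxy-4-methoxy-2-({[tri(propan-2-yl)silyl]oxy}methyl)phenyl](3,5-dimethoxyphenyl)methanone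
Conditions: BCl3 (1.2 equiv), CH2Cl2, −78 to −20 °C; then H2O
Reagents that add atoms: none
Why: Chelation-controlled Lewis-acid ether cleavage, boron bound to the ketone oxygen removing only the methyl ether ortho to the carbonyl group.

Step 6
Reactants: 9 [3-bromo-6-hydroxy-4-methoxy-2-({[tri(propan-2-yl)silyl]oxy}methyl)phenyl](3,5-dimethoxyphenyl)methanone; 10 1-(chloromethyl)-4-methoxybenzene
Product: 11 {3-bromo-4-methoxy-6-[(4-methoxyphenyl)methoxy]-2-({[tri(propan-2-yl)silyl]oxy}methyl)phenyl}(3,5-dimethoxyphenyl)methanone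
Conditions: K2CO3, tetrabutylammonium iodide (cat.), DMF, 60 °C
Reagents that add atoms: none
Why: Williamson ether synthesis on the phenoxide brings in the benzylic CH2 that becomes Ca.

Step 7
Reactants: 11 {3-bromo-4-methoxy-6-[(4-methoxyphenyl)methoxy]-2-({[tri(propan-2-yl)silyl]oxy}methyl)phenyl}(3,5-dimethoxyphenyl)methanone
Product: 12 {3-bromo-4-methoxy-6-[(4-methoxyphenyl)methoxy]-2-({[tri(propan-2-yl)silyl]oxy}methyl)phenyl}(3,5-dimethoxyphenyl)methanone hydrazone (C=N–NH2; E/Z mixture)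
Conditions: N2H4·H2O (excess), AcOH (cat.), EtOH, 80 °C, sealed tube
Reagents that add atoms: hydrazine hydrate, NN.O
Why: Acid-catalysed hydrazone condensation gives the precursor of the diaryl diazo compound.

Step 8
Reactants: 12 {3-bromo-4-methoxy-6-[(4-methoxyphenyl)methoxy]-2-({[tri(propan-2-yl)silyl]oxy}methyl)phenyl}(3,5-dimethoxyphenyl)methanone hydrazone
Product: 14 (2R,3S)-5-bromo-3-(3,5-dimethoxyphenyl)-6-methoxy-2-(4-methoxyphenyl)-4-({[tri(propan-2-yl)silyl]oxy}methyl)-2,3-dihydro-1-benzofuran (2,3-cis), via diaryldiazomethane 13 (not isolated)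
Conditions: MnO2 (8 equiv), CH2Cl2, 0 °C, filter; then dirhodium tetrakis[(1-adamantyl)(phthalimido)acetate], Rh2(PTAD)4 (1 mol %, enantiomer that gives Cb S), CH2Cl2, 0 °C
Reagents that add atoms: none
Why: Hydrazone oxidation to the diazo compound and rhodium-carbene intramolecular 1,5 C–H insertion into the benzylic ether C–H, the concerted insertion giving the 2,3-cis ring and the chiral carboxylate ligands fixing Cb as S (Ca is R at this stage).

Step 9
Reactants: 14 (2R,3S)-5-bromo-3-(3,5-dimethoxyphenyl)-6-methoxy-2-(4-methoxyphenyl)-4-({[tri(propan-2-yl)silyl]oxy}methyl)-2,3-dihydro-1-benzofuran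
Product: 15 [(2R,3S)-5-bromo-3-(3,5-dimethoxyphenyl)-6-methoxy-2-(4-methoxyphenyl)-2,3-dihydro-1-benzofuran-4-yl]methanol
Conditions: Bu4NF, THF, 0 °C to rt
Reagents that add atoms: none
Why: Fluoride-induced desilylation frees the benzylic alcohol without touching the stereocentres.

Step 10
Reactants: 15 [(2R,3S)-5-bromo-3-(3,5-dimethoxyphenyl)-6-methoxy-2-(4-methoxyphenyl)-2,3-dihydro-1-benzofuran-4-yl]methanol
Product: 16 (2R,3S)-5-bromo-3-(3,5-dimethoxyphenyl)-6-methoxy-2-(4-methoxyphenyl)-2,3-dihydro-1-benzofuran-4-carbaldehyde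
Conditions: Dess–Martin periodinane, CH2Cl2, rt
Reagents that add atoms: none
Why: Dess–Martin oxidation of the benzylic alcohol to the aldehyde under neutral conditions that leave Ca and Cb untouched.

Step 11
Reactants: 16 (2R,3S)-5-bromo-3-(3,5-dimethoxyphenyl)-6-methoxy-2-(4-methoxyphenyl)-2,3-dihydro-1-benzofuran-4-carbaldehyde; 17 (2,4-dimethoxyphenyl)acetic acid
Product: 19 3-[(2R,3S)-5-bromo-3-(3,5-dimethoxyphenyl)-6-methoxy-2-(4-methoxyphenyl)-2,3-dihydro-1-benzofuran-4-yl]-2-(2,4-dimethoxyphenyl)-3-hydroxypropanoic acid (diastereomer mixture at the two new carbons), via magnesium enediolate 18 (not isolated)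
Conditions: 17, i-PrMgCl (2.1 equiv), THF, 0 to 40 °C; then 16, −40 °C to rt; aq HCl to pH 3
Reagents that add atoms: none
Why: Ivanov reaction, an intermolecular aldol addition of the arylacetic acid enediolate to the hindered aldehyde that joins the two fragments through the future CH2–CH(aryl) bond; the weakly basic magnesium enediolate at low temperature leaves the Cb–H alone, and the two new centres are erased in step 12.

Step 12
Reactants: 19 3-[(2R,3S)-5-bromo-3-(3,5-dimethoxyphenyl)-6-methoxy-2-(4-methoxyphenyl)-2,3-dihydro-1-benzofuran-4-yl]-2-(2,4-dimethoxyphenyl)-3-hydroxypropanoic acid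
Product: 20 (2R,3S)-5-bromo-4-[2-(2,4-dimethoxyphenyl)ethenyl]-3-(3,5-dimethoxyphenyl)-6-methoxy-2-(4-methoxyphenyl)-2,3-dihydro-1-benzofuran (E/Z mixture)
Conditions: Me2NCH(OCH2CMe3)2 (3 equiv), toluene, 90 °C
Reagents that add atoms: none
Why: Decarboxylative dehydration of the β-hydroxy acid (anti elimination of the formamide-acetal-activated hydroxyl together with loss of CO2) gives the stilbene, whose geometry is irrelevant for the next step.

Step 13
Reactants: 20 (2R,3S)-5-bromo-4-[2-(2,4-dimethoxyphenyl)ethenyl]-3-(3,5-dimethoxyphenyl)-6-methoxy-2-(4-methoxyphenyl)-2,3-dihydro-1-benzofuran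
Product: 22 tetracyclic bromide (Ca-S,Cb-S,Cc-S; trans first dihydrofuran ring; seven-membered ring closed), via cis-fused tetracycle 21 (not isolated)
Conditions: CF3CO2H/CH2Cl2 (1:4), 0 °C to rt
Reagents that add atoms: none
Why: Protonation of the alkene at the carbon next to the central ring gives the 2,4-dimethoxybenzylic cation, which closes the seven-membered ring by intramolecular Friedel–Crafts alkylation of the 3,5-dimethoxyphenyl ring, the aryl group being placed away from the peri methoxy group (Cc S from Cb S, as in the acid conversion of ε-viniferin into ampelopsin B), while the same acid reversibly opens the dihydrofuran at Ca through the 4-methoxybenzylic cation and re-closes it to the more stable trans ring (Ca S).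

Step 14
Reactants: 22 tetracyclic bromide; 5 N,3,5-trimethoxy-N-methylbenzamide
Product: 25 tetracyclic ketone (3,5-dimethoxybenzoyl group in place of the bromine; Ca-S,Cb-S,Cc-S), via aryllithium 23 (not isolated), via lithium hemiaminal adduct 24 (not isolated)
Conditions: n-BuLi (1.1 equiv), THF, −78 °C; then 5, −78 to 0 °C; cold 1 M HCl
Reagents that add atoms: none
Why: Lithium–bromine exchange and Weinreb ketone synthesis, the substrate carrying only ethers and non-acidic methine hydrogens.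

Step 15
Reactants: 25 tetracyclic ketone
Product: 26 tetracyclic hydroxy ketone (the methyl ether ortho to the ketone cleaved to the phenol)
Conditions: BCl3 (2 equiv), CH2Cl2, −78 to −20 °C; then H2O
Reagents that add atoms: none
Why: Chelation-controlled Lewis-acid demethylation removes only the methoxy group ortho to the new ketone.

Step 16
Reactants: 26 tetracyclic hydroxy ketone; 10 1-(chloromethyl)-4-methoxybenzene
Product: 27 tetracyclic ketone 4-methoxybenzyl ether
Conditions: K2CO3, tetrabutylammonium iodide (cat.), DMF, 60 °C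
Reagents that add atoms: none
Why: Williamson ether synthesis installs the benzylic CH2 that becomes Ce.

Step 17
Reactants: 27 tetracyclic ketone 4-methoxybenzyl ether
Product: 28 tetracyclic hydrazone (C=N–NH2 in place of C=O; E/Z mixture)
Conditions: N2H4·H2O (excess), AcOH (cat.), EtOH, 80 °C, sealed tube
Reagents that add atoms: hydrazine hydrate, NN.O
Why: Acid-catalysed hydrazone condensation, as in step 7.

Step 18
Reactants: 28 tetracyclic hydrazone
Product: 30 pentacyclic octamethyl ether (Ca-S,Cb-S,Cc-S,Cd-R,Ce-S; second dihydrofuran ring cis), via diaryldiazomethane 29 (not isolated)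
Conditions: MnO2 (8 equiv), CH2Cl2, 0 °C, filter; then dirhodium tetrakis[(1-adamantyl)(phthalimido)acetate], Rh2(PTAD)4 (1 mol %, enantiomer as required for Cd R), CH2Cl2, 0 °C
Reagents that add atoms: none
Why: Second rhodium-carbene 1,5 C–H insertion, now using the mirror-image catalyst so that reagent control sets Cd as R (cis ring, Ce S); insertion into the oxygen-activated ether C–H is preferred over the Cc–H bond, which the seven-membered ring holds away from the carbene.

Step 19
Reactants: 30 pentacyclic octamethyl ether (cis second dihydrofuran)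
Product: 31 octa-O-methyl ether of the target (Ca-S,Cb-S,Cc-S,Cd-R,Ce-R; both dihydrofurans trans)
Conditions: CF3CO2H/CH2Cl2 (1:4), rt
Reagents that add atoms: none
Why: Acid-mediated epimerisation at Ce by reversible ring opening to the 4-methoxybenzylic cation and re-closure to the thermodynamically favoured trans ring, the other centres being either not ionisable or already in their stable configuration; the step is an isomerisation in which no atoms are gained or lost.

Step 20
Reactants: 31 octa-O-methyl ether of the target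
Product: 32 target compound CNP0154047.3 (Ca-S,Cb-S,Cc-S,Cd-R,Ce-R)
Conditions: BBr3 (16 equiv), CH2Cl2, −78 °C to rt; then H2O
Reagents that add atoms: none
Why: Lewis-acid cleavage of all eight aryl methyl ethers by BBr3; any boron-induced opening of the dihydrofurans re-closes to the trans rings on work-up.

**Compound list**

1 | (3,5-dimethoxyphenyl)methanol | COc1cc(CO)cc(OC)c1 | starting material
2 | [(3,5-dimethoxyphenyl)methoxy]tri(propan-2-yl)silane | COc1cc(CO[Si](C(C)C)(C(C)C)C(C)C)cc(OC)c1 | intermediate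
3 | [(2,6-dibromo-3,5-dimethoxyphenyl)methoxy]tri(propan-2-yl)silane | COc1cc(OC)c(Br)c(CO[Si](C(C)C)(C(C)C)C(C)C)c1Br | intermediate
4 | 3,5-dimethoxybenzoyl chloride | COc1cc(OC)cc(C(Cl)=O)c1 | starting material
5 | N,3,5-trimethoxy-N-methylbenzamide | CON(C)C(=O)c1cc(OC)cc(OC)c1 | intermediate
6 | [3-bromo-4,6-dimethoxy-2-({[tri(propan-2-yl)silyl]oxy}methyl)phenyl]lithium (not isolated) | COc1cc(OC)c([Li])c(CO[Si](C(C)C)(C(C)C)C(C)C)c1Br | intermediate
7 | lithium hemiaminal adduct of the aryllithium and the Weinreb amide (not isolated) | COc1cc(OC)c(C(O[Li])(N(C)OC)c2cc(OC)cc(OC)c2)c(CO[Si](C(C)C)(C(C)C)C(C)C)c1Br | intermediate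
8 | [3-bromo-4,6-dimethoxy-2-({[tri(propan-2-yl)silyl]oxy}methyl)phenyl](3,5-dimethoxyphenyl)methanone | COc1cc(OC)c(C(=O)c2cc(OC)cc(OC)c2)c(CO[Si](C(C)C)(C(C)C)C(C)C)c1Br | intermediate
9 | [3-bromo-6-hydroxy-4-methoxy-2-({[tri(propan-2-yl)silyl]oxy}methyl)phenyl](3,5-dimethoxyphenyl)methanone | COc1cc(O)c(C(=O)c2cc(OC)cc(OC)c2)c(CO[Si](C(C)C)(C(C)C)C(C)C)c1Br | intermediate
10 | 1-(chloromethyl)-4-methoxybenzene | COc1ccc(CCl)cc1 | starting material
11 | {3-bromo-4-methoxy-6-[(4-methoxyphenyl)methoxy]-2-({[tri(propan-2-yl)silyl]oxy}methyl)phenyl}(3,5-dimethoxyphenyl)methanone | COc1ccc(COc2cc(OC)c(Br)c(CO[Si](C(C)C)(C(C)C)C(C)C)c2C(=O)c2cc(OC)cc(OC)c2)cc1 | intermediate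
12 | {3-bromo-4-methoxy-6-[(4-methoxyphenyl)methoxy]-2-({[tri(propan-2-yl)silyl]oxy}methyl)phenyl}(3,5-dimethoxyphenyl)methanone hydrazone | COc1ccc(COc2cc(OC)c(Br)c(CO[Si](C(C)C)(C(C)C)C(C)C)c2C(=NN)c2cc(OC)cc(OC)c2)cc1 | intermediate
13 | diaryldiazomethane from the hydrazone (not isolated) | COc1ccc(COc2cc(OC)c(Br)c(CO[Si](C(C)C)(C(C)C)C(C)C)c2C(=[N+]=[N-])c2cc(OC)cc(OC)c2)cc1 | intermediate
14 | (2R,3S)-5-bromo-3-(3,5-dimethoxyphenyl)-6-methoxy-2-(4-methoxyphenyl)-4-({[tri(propan-2-yl)silyl]oxy}methyl)-2,3-dihydro-1-benzofuran (cis) | COc1ccc([C@@H]2Oc3cc(OC)c(Br)c(CO[Si](C(C)C)(C(C)C)C(C)C)c3[C@@H]2c2cc(OC)cc(OC)c2)cc1 | intermediate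
15 | [(2R,3S)-5-bromo-3-(3,5-dimethoxyphenyl)-6-methoxy-2-(4-methoxyphenyl)-2,3-dihydro-1-benzofuran-4-yl]methanol | COc1ccc([C@@H]2Oc3cc(OC)c(Br)c(CO)c3[C@@H]2c2cc(OC)cc(OC)c2)cc1 | intermediate
16 | (2R,3S)-5-bromo-3-(3,5-dimethoxyphenyl)-6-methoxy-2-(4-methoxyphenyl)-2,3-dihydro-1-benzofuran-4-carbaldehyde | COc1ccc([C@@H]2Oc3cc(OC)c(Br)c(C=O)c3[C@@H]2c2cc(OC)cc(OC)c2)cc1 | intermediate
17 | (2,4-dimethoxyphenyl)acetic acid | COc1ccc(CC(=O)O)c(OC)c1 | starting material
18 | bis(chloromagnesium) enediolate of (2,4-dimethoxyphenyl)acetic acid (Ivanov reagent, not isolated) | COc1ccc(C=C(O[Mg]Cl)O[Mg]Cl)c(OC)c1 | intermediate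
19 | 3-[(2R,3S)-5-bromo-3-(3,5-dimethoxyphenyl)-6-methoxy-2-(4-methoxyphenyl)-2,3-dihydro-1-benzofuran-4-yl]-2-(2,4-dimethoxyphenyl)-3-hydroxypropanoic acid (mixture at the two chain carbons) | COc1ccc([C@@H]2Oc3cc(OC)c(Br)c(C(O)C(C(=O)O)c4ccc(OC)cc4OC)c3[C@@H]2c2cc(OC)cc(OC)c2)cc1 | intermediate
20 | (2R,3S)-5-bromo-4-[2-(2,4-dimethoxyphenyl)ethenyl]-3-(3,5-dimethoxyphenyl)-6-methoxy-2-(4-methoxyphenyl)-2,3-dihydro-1-benzofuran (E/Z mixture) | COc1ccc([C@@H]2Oc3cc(OC)c(Br)c(C=Cc4ccc(OC)cc4OC)c3[C@@H]2c2cc(OC)cc(OC)c2)cc1 | intermediate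
21 | cis-fused tetracyclic bromide (Ca R, Cb S, Cc S; seven-membered ring closed, not isolated) | COc1ccc([C@@H]2Oc3cc(OC)c(Br)c4c3[C@@H]2c2cc(OC)cc(OC)c2[C@H](c2ccc(OC)cc2OC)C4)cc1 | intermediate
22 | tetracyclic bromide (Ca S, Cb S, Cc S): trans dihydrobenzofuran bridged from its 3-aryl ring to C4 by CH(2,4-dimethoxyphenyl)–CH2; Br at C5, OMe at C6 | COc1ccc([C@H]2Oc3cc(OC)c(Br)c4c3[C@@H]2c2cc(OC)cc(OC)c2[C@H](c2ccc(OC)cc2OC)C4)cc1 | intermediate
23 | tetracyclic aryllithium (Li in place of Br, not isolated) | COc1ccc([C@H]2Oc3cc(OC)c([Li])c4c3[C@@H]2c2cc(OC)cc(OC)c2[C@H](c2ccc(OC)cc2OC)C4)cc1 | intermediate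
24 | lithium hemiaminal adduct of the tetracyclic aryllithium and the Weinreb amide (not isolated) | COc1ccc([C@H]2Oc3cc(OC)c(C(O[Li])(N(C)OC)c5cc(OC)cc(OC)c5)c4c3[C@@H]2c2cc(OC)cc(OC)c2[C@H](c2ccc(OC)cc2OC)C4)cc1 | intermediate
25 | tetracyclic ketone (3,5-dimethoxybenzoyl in place of the bromine) | COc1ccc([C@H]2Oc3cc(OC)c(C(=O)c5cc(OC)cc(OC)c5)c4c3[C@@H]2c2cc(OC)cc(OC)c2[C@H](c2ccc(OC)cc2OC)C4)cc1 | intermediate
26 | tetracyclic hydroxy ketone (OH ortho to the ketone) | COc1ccc([C@H]2Oc3cc(O)c(C(=O)c5cc(OC)cc(OC)c5)c4c3[C@@H]2c2cc(OC)cc(OC)c2[C@H](c2ccc(OC)cc2OC)C4)cc1 | intermediate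
27 | tetracyclic ketone 4-methoxybenzyl ether | COc1ccc([C@H]2Oc3cc(OCc6ccc(OC)cc6)c(C(=O)c5cc(OC)cc(OC)c5)c4c3[C@@H]2c2cc(OC)cc(OC)c2[C@H](c2ccc(OC)cc2OC)C4)cc1 | intermediate
28 | tetracyclic hydrazone (C=N–NH2 in place of C=O) | COc1ccc([C@H]2Oc3cc(OCc6ccc(OC)cc6)c(C(=NN)c5cc(OC)cc(OC)c5)c4c3[C@@H]2c2cc(OC)cc(OC)c2[C@H](c2ccc(OC)cc2OC)C4)cc1 | intermediate
29 | tetracyclic diaryldiazomethane (not isolated) | COc1ccc([C@H]2Oc3cc(OCc6ccc(OC)cc6)c(C(=[N+]=[N-])c5cc(OC)cc(OC)c5)c4c3[C@@H]2c2cc(OC)cc(OC)c2[C@H](c2ccc(OC)cc2OC)C4)cc1 | intermediate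
30 | pentacyclic octamethyl ether, second dihydrofuran cis (Ca S, Cb S, Cc S, Cd R, Ce S) | COc1ccc([C@H]2Oc3cc4c(c5c3[C@@H]2c2cc(OC)cc(OC)c2[C@H](c2ccc(OC)cc2OC)C5)[C@@H](c2cc(OC)cc(OC)c2)[C@@H](c2ccc(OC)cc2)O4)cc1 | intermediate
31 | octa-O-methyl ether of the target (Ca S, Cb S, Cc S, Cd R, Ce R) | COc1ccc([C@H]2Oc3cc4c(c5c3[C@@H]2c2cc(OC)cc(OC)c2[C@H](c2ccc(OC)cc2OC)C5)[C@@H](c2cc(OC)cc(OC)c2)[C@H](c2ccc(OC)cc2)O4)cc1 | intermediate
32 | CNP0154047.3 (Ca S, Cb S, Cc S, Cd R, Ce R) | Oc1ccc([C@H]2Oc3cc4c(c5c3[C@@H]2c2cc(O)cc(O)c2[C@H](c2ccc(O)cc2O)C5)[C@@H](c2cc(O)cc(O)c2)[C@H](c2ccc(O)cc2)O4)cc1 | target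

**Totals and risks**

Total step count: 20. Longest linear sequence: 19 steps (steps 1, 2 and 4 to 20; step 3 is a one-step branch).

Most likely to fail, first: step 7, hydrazone formation at a diaryl ketone flanked by two ortho substituents. The fallback sets out from ketone 11. Lawesson's reagent in toluene at 110 °C converts it into the diaryl thioketone F1, which condenses with hydrazine hydrate at room temperature, losing hydrogen sulfide. This gives hydrazone 12, where the route is rejoined.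

Second: step 11, the aldol addition to a di-ortho-substituted aldehyde, where retro-aldol cleavage or deprotonation at Cb under basic conditions could intervene. The fallback sets out from aldehyde 16 and acid 17 and avoids a basic medium. Acid 17 is esterified (MeOH, H2SO4) to methyl (2,4-dimethoxyphenyl)acetate F2. LiN(i-Pr)2 and Me3SiCl turn this into the ketene silyl acetal F3. F3 adds to 16 under BF3·OEt2 in CH2Cl2 at −78 °C (Mukaiyama aldol) to give the β-hydroxy methyl ester F4. Saponification by LiOH in THF/water returns β-hydroxy acid 19.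

Third: step 18, the second C–H insertion on the congested tetracycle, where yield and selectivity are least certain. The fallback sets out from ketone 25 and builds the second dihydrofuran ring by ionic chemistry. Trimethylsulfonium iodide and n-BuLi give the 2,2-diaryl epoxide F5 (Corey–Chaykovsky). ZnI2 rearranges it to the diarylacetaldehyde F6 (Meinwald). 4-MeOC6H4MgBr adds to give the carbinol F7. BBr3 then removes all nine methyl ethers and closes the second dihydrofuran ring trans through the 4-hydroxybenzylic cation. The sequence is not selective at Cd, so target 32 is formed together with its Cd,Ce-epimer F8; the two are diastereomers and are separated by preparative HPLC. The route is rejoined at 32.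

**Further compounds**

F1 | step 7 | {3-bromo-4-methoxy-6-[(4-methoxyphenyl)methoxy]-2-({[tri(propan-2-yl)silyl]oxy}methyl)phenyl}(3,5-dimethoxyphenyl)methanethione | COc1ccc(COc2cc(OC)c(Br)c(CO[Si](C(C)C)(C(C)C)C(C)C)c2C(=S)c2cc(OC)cc(OC)c2)cc1
F2 | step 11 | methyl (2,4-dimethoxyphenyl)acetate | COC(=O)Cc1ccc(OC)cc1OC
F3 | step 11 | [2-(2,4-dimethoxyphenyl)-1-methoxyethenyl]oxy(trimethyl)silane | COC(=Cc1ccc(OC)cc1OC)O[Si](C)(C)C
F4 | step 11 | methyl ester of β-hydroxy acid 19 (mixture at the two chain carbons) | COc1ccc([C@@H]2Oc3cc(OC)c(Br)c(C(O)C(C(=O)OC)c4ccc(OC)cc4OC)c3[C@@H]2c2cc(OC)cc(OC)c2)cc1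
F5 | step 18 | 2-(3,5-dimethoxyphenyl)oxiran-2-yl derivative of 25 (C=O converted into the spiro CH2–O epoxide; mixture at the new carbon) | COc1ccc([C@H]2Oc3cc(OC)c(C5(CO5)c6cc(OC)cc(OC)c6)c4c3[C@@H]2c2cc(OC)cc(OC)c2[C@H](c2ccc(OC)cc2OC)C4)cc1
F6 | step 18 | diarylacetaldehyde, CH(CHO)(3,5-dimethoxyphenyl) in place of the ketone of 25 (mixture at Cd) | COc1ccc([C@H]2Oc3cc(OC)c(C(C=O)c6cc(OC)cc(OC)c6)c4c3[C@@H]2c2cc(OC)cc(OC)c2[C@H](c2ccc(OC)cc2OC)C4)cc1
F7 | step 18 | carbinol, CH(3,5-dimethoxyphenyl)–CH(OH)(4-methoxyphenyl) in place of the ketone of 25 (mixture at Cd and Ce) | COc1ccc([C@H]2Oc3cc(OC)c(C(C(O)c5ccc(OC)cc5)c6cc(OC)cc(OC)c6)c4c3[C@@H]2c2cc(OC)cc(OC)c2[C@H](c2ccc(OC)cc2OC)C4)cc1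
F8 | step 18 | Cd,Ce-epimer of the target (Ca S, Cb S, Cc S, Cd S, Ce S) | Oc1ccc([C@H]2Oc3cc4c(c5c3[C@@H]2c2cc(O)cc(O)c2[C@H](c2ccc(O)cc2O)C5)[C@H](c2cc(O)cc(O)c2)[C@@H](c2ccc(O)cc2)O4)cc1
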